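The vessel is closed, stirred and isothermal, and its contents appear as peaks of five species, while reagent and intermediate B have no column.

| flask | starting material | reagent | remark | time |
|---|---|---|---|---|
| Wednesday's | 0.19 M | 0.42 M | run made earlier |  |
| Sunday's | 0.14 M | 0.42 M | run made earlier |  |
| winter | 0.28 M | 0.420 M |  | 80 min |
| midnight | 0.28 M | 1.30 M |  | 80 min |

| run | time / min | intermediate A / % | over-reaction product / % | target / % | starting material / % | intermediate C / % |
|---|---|---|---|---|---|---|
| Wednesday's | 1.33 | 6.1 | 0.1 | 0.7 | 92.1 | 0.1 |
| Wednesday's | 3.00 | 10.2 | 0 | 1.2 | 83.5 | 0.6 |
| Wednesday's | 6.00 | 12.4 | 0 | 6.8 | 71.6 | 2.5 |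
| Wednesday's | 15.0 | 9.5 | 1.8 | 26.3 | 49.2 | 6.4 |
| Sunday's | 1.33 | 6.0 | 0 | 0 | 92.1 | 0.2 |
| Sunday's | 3.00 | 10.1 | 0 | 1.2 | 83.7 | 0.9 |
| Sunday's | 6.00 | 12.3 | 0.4 | 7.4 | 70.6 | 2.0 |
| Sunday's | 15.0 | 8.9 | 1.7 | 27.6 | 46.7 | 6.4 |

(readings scatter by 0.3 percentage points)

- which of these there is most of at the end, counted by the starting material in it, winter (starting material / intermediate A / over-reaction product / target / intermediate C)
- which of these there is most of at the end, counted by the starting material in it, midnight (starting material / intermediate A / over-reaction product / target / intermediate C)
- final amount of the leader among these, as a percentage of the starting material charged, in winter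
- final amount of the leader among these, as a percentage of the starting material charged, in midnight

- steps thought possible: starting material + reagent -> intermediate A; reagent + intermediate A -> intermediate B; intermediate B -> target; intermediate B <-> intermediate C; reagent + target -> over-reaction product

Wednesday's and Sunday's runs share the same c(reagent), yet at 15.0 min Sunday's run holds 46.7 % of its starting material, less than Wednesday's 49.2 %. That gap of 2.5 percentage points stands against a scatter of 0.3 points, and the two runs differ in c(starting material) charged, but reagent itself is unread. We therefore reckon reagent from the steps: intermediate A costs one reagent, intermediate B, target and intermediate C two, and over-reaction product 3.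

For winter, c(reagent) charged over c(starting material) charged is 1.50, and this ratio is the reagent budget. Winter's budget is below the price of target, so reagent is the limiting reagent there. Our own reckoning for winter takes the forecast's 6 % intermediate A, 6 % intermediate C and 7 % over-reaction product, supposes the full budget spent, and lets the remainder buy target: 55.5 %. Midnight's budget of 4.64 is above 3, so reagent sets no stop on over-reaction in midnight.

The forecast names target at 49 % for winter, below our figure, and over-reaction product at 75 % for midnight: “Winter has only 1.5 equivalents of reagent and each product needs 2, so reagent starves.”

Winter ends with target leading at 57.1 %, and midnight with over-reaction product leading at 72.4 %.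

    starting material + reagent → intermediate A (k = 0.00246 M⁻¹ s⁻¹)
    reagent + intermediate A → intermediate B (k = 0.0142 M⁻¹ s⁻¹)
    intermediate B → target (k = 0.00507 s⁻¹)
    intermediate B ⇌ intermediate C (K = 1.23, k = 0.00184 s⁻¹)
    reagent + target → over-reaction product (k = 5.54 × 10⁻⁴ M⁻¹ s⁻¹)

Winter has spent 1.44 of its budget of 1.50 by 80.0 min, with 4.1 % of its reagent charge left. At that moment the half-life of starting material by the first step in winter is 4.5 h, longer than the run's 80 min, and 28.6 % of the starting material stands unreacted. The neighbour flask, winter with 0.11 M of starting material, has a budget of 3.82, above 3, and at 80.0 min it holds 43.1 % of its reagent charge, with 28.7 % over-reaction product.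

(Readings and results were computed from invented constants.)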